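If the shares read in the ochre and teal runs are multiplied by their charges, Q nearly coincides at 20.0 min: 0.0903 M and 0.0878 M. The charges differ by a factor of 1.57, so in these two runs Q does not follow the charge. Between 15.0 min and 20.0 min, Q also stays flat within the scatter in both runs.

| flask | X | remark | time |
|---|---|---|---|
| ochre | 0.42 M | run made earlier |  |
| teal | 0.66 M | run made earlier |  |
| flask | 0.30 M |  | 25 min |

- ochre (time / min: Q / %, G / %): 5.00: 8.8, 0.7; 6.00: 12.4, 1.4; 10.0: 15.8, 3.2; 15.0: 20.3, 4.7; 20.0: 21.5, 6.2
- teal (time / min: Q / %, G / %): 5.00: 3.2, 0; 6.00: 6.8, 0; 10.0: 10.4, 1.1; 15.0: 14.5, 0.8; 20.0: 13.3, 4.6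

(scatter of a reading: 1 percentage point)

1. time, not beyond 25 min, at which the flask holds most Q
2. the amount of Q, in percent of the X charged, at that time

- given per volume of solution although it is solid: X
- what was read earlier has a scatter of 1 percentage point, one standard deviation
- at the start none of X is in solution

The flask's charge is the smallest, so the same amount of Q is a larger fraction of it. That fraction is the ceiling share: the mean amount of Q on the flat stretch, divided by the charge.

mean amount of Q = 0.0898 M

ceiling share = 29.9 %

The weak link is the solid: the ceiling assumes that X, the limiting reagent, lasts. A balance on the flask's charge tests this.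

solid X left = whole charge − Q − G − forms not read

Q + G at 20.0 min = 38.8 % of this charge by ochre, 39.4 % by teal

If the flask holds the same amounts as these runs, that use is a floor, since forms not read draw on the same charge. By this estimate, solid left at that time is below 61.2 %, and the end of the solid may come early. This reckoning commits to 29.9 % near 20.0 min.

The forecast gives 31 % (27 % to 35 %) at 22 min (16 min to 25 min), on the ground that the flask should “follow the same absolute curve unless its solid runs low”. Its time is later than the one committed to here.

The flask gives 29.2 % at 18.6 min.

    X ⇌ Z, rate k1*(cs1 - [Z]) while solid is left; crystals form when [Z] > cs1 (solubility = 0.130 M, k = 0.183 min⁻¹)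
    Q ⇌ E (K = 18.0, k = 0.120 min⁻¹)
    G → D (k = 2.41 × 10⁻⁴ min⁻¹)
    E → G (k = 0.110 min⁻¹)
    Z → Q (k = 0.341 min⁻¹)
    E ⇌ J (K = 17.0, k = 0.430 min⁻¹)
    Q → L (k = 0.0456 min⁻¹)

In the flask, X stands at 30.2 % at 12.5 min and at 0 % at 18.6 min. The result is 0.70 percentage points below the ceiling share.

With 0.18 M of X, the ceiling share is 49.9 %. The computed flask reaches 39.9 %, which is lower, and X stands at 0 % at 25.0 min.

The data are simulated on assumed constants, noise included.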